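Ring A is cut across C1–C10 and C4–C5: a labdane ring A that carries quaternary C4 and C10 flanking C5 and an oxygen at C2 is the retron of a 2-silyloxydiene (C1–C4) adding to an enal whose alkene is C5=C10. One catalytic, enantioselective (4+2) cycloaddition therefore closes ring A, forges both quaternary carbons and fixes C4, C5 and C10, leaving a C6 aldehyde and a C9 ester trans to each other for ring B. The precursors are an (E)-4-methyl-2,5-bis(silyloxy)penta-1,3-diene and methyl (E)-2-methyl-4-oxobut-2-enoate. Ring B follows by metathesis; C6 is set by catalyst-controlled reduction and C2 by thermodynamic reduction.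

Key step: step 5

Assumption: one enantiomer of the oxazaborolidinium, chosen by trial, is taken to leave open the enal face that gives 9 as drawn; either catalyst enantiomer is available from the corresponding α,α-diphenylprolinol.

Design remark: the C19 oxygen is carried as a TBS (tert-butyldimethylsilyl) ether, so the final deprotection is a fluoride step that spares the butenolide and the C8=C9 alkene. Locants are labdane numbers; α/β refer to the usual labdane drawing (C20 methyl β).

Step 1
Reactants: 1 1-(tert-butyldimethylsilyloxy)propan-2-one; 2 1-(triphenylphosphoranylidene)propan-2-one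
Product: 3 (E)-5-(tert-butyldimethylsilyloxy)-4-methylpent-3-en-2-one
Conditions: toluene, 110 °C; chromatography to remove the minor Z isomer
Reagents that add atoms: none
Why: Wittig olefination of a stabilised acylmethylene ylide with an activated α-oxygenated ketone should place the acetyl group trans to the larger CH2OTBS substituent, so the E enone is expected to predominate.

Step 2
Reactants: 3 (E)-5-(tert-butyldimethylsilyloxy)-4-methylpent-3-en-2-one
Product: 4 (E)-2,5-bis(tert-butyldimethylsilyloxy)-4-methylpenta-1,3-diene (fragment 1)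
Conditions: TBSOTf, Et3N, CH2Cl2, 0 °C
Reagents that add atoms: tert-butyldimethylsilyl triflate, CC(C)(C)[Si](C)(C)OS(=O)(=O)C(F)(F)F
Why: Soft enolisation (O-silylation, then removal of a proton from the unhindered α′-methyl by the amine) gives the cross-conjugated 2-silyloxydiene and leaves the C3=C4 geometry untouched.

Step 3
Reactants: 5 2,2-dimethoxyacetaldehyde; 6 methyl 2-(triphenylphosphoranylidene)propanoate
Product: 7 methyl (E)-4,4-dimethoxy-2-methylbut-2-enoate
Conditions: CH2Cl2, rt
Reagents that add atoms: none
Why: Wittig reaction of an α-methyl stabilised ylide with an aldehyde gives the E trisubstituted enoate, with the ester trans to the acetal carbon.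

Step 4
Reactants: 7 methyl (E)-4,4-dimethoxy-2-methylbut-2-enoate
Product: 8 methyl (E)-2-methyl-4-oxobut-2-enoate (fragment 2)
Conditions: p-TsOH (cat.), THF/H2O, rt
Reagents that add atoms: water, O
Why: Mild acid-catalysed acetal hydrolysis should release the aldehyde without E-to-Z isomerisation, which would lead on to a hydroxybutenolide.

Step 5
Reactants: 4 (E)-2,5-bis(tert-butyldimethylsilyloxy)-4-methylpenta-1,3-diene; 8 methyl (E)-2-methyl-4-oxobut-2-enoate
Product: 9 methyl 3-(tert-butyldimethylsilyloxy)-5-[(tert-butyldimethylsilyloxy)methyl]-6-formyl-1,5-dimethylcyclohex-3-ene-1-carboxylate (ring A: C2=C3 silyl enol ether; C10 methyl β and C9 ester α; H5 α and C6 formyl β; C19 CH2OTBS β and C18 methyl α)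
Conditions: triflimide salt of 3,3-diphenyl-1-(o-tolyl)tetrahydro-1H,3H-pyrrolo[1,2-c][1,3,2]oxazaborole (0.20 equiv of the enantiomer that furnishes 9, made in situ from the oxazaborolidine and Tf2NH, 0.18 equiv), 4 (1.5 equiv), CH2Cl2, −78 to −40 °C
Reagents that add atoms: none
Why: The protonated oxazaborolidine binds the formyl oxygen of 8 (the ester is the weaker donor), so the nucleophilic C1 terminus of the silyl enol ether attacks C10, β to the bound aldehyde, and C4 then bonds to C5; the closest known reactions are the strong-acid-catalysed Diels–Alder reactions of 4,4-disubstituted 2-silyloxydienes with enals and the oxazaborolidinium-catalysed cycloadditions of 2-silyloxydienes. Ring A closes as a suprafacial (4+2) six-membered closure; if the event is stepwise, the second bond should form by a 6-(enolexo)-endo-trig collapse of the boron enolate onto the silyloxyallyl cation faster than rotation about C5–C10, giving the same product. C10 relative to C5 follows from the E geometry of 8 (formyl and ester trans, so C6 ends cis to the C10 methyl); C4 relative to C5 follows from the E diene geometry together with the formyl-endo transition state, which puts the outward CH2OTBS cis to C6 (the axial C19 arrangement); the absolute configuration of all three centres comes from the enal face left open by the catalyst. The step needs regiocontrol, which the 2-silyloxy group and the aldehyde-bound acid impose in the same sense, endo control, which the complexed formyl group provides, and enough reactivity to join two fully substituted carbons despite the inward C4 methyl, which cationic activation and the electron-rich diene should supply.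

Step 6
Reactants: 9 ring A aldehyde ester
Product: 10 C6 vinyl carbinol of 9 (methyl ester retained; mixture of C6 epimers)
Conditions: CH2=CHMgBr, THF, −78 °C, cold quench
Reagents that add atoms: vinylmagnesium bromide, C=C[Mg]Br
Why: Grignard 1,2-addition to the aldehyde is much faster than attack on the neopentyl methyl ester at −78 °C, and the facial outcome is immaterial because the carbinol is oxidised in the next step.

Step 7
Reactants: 10 C6 vinyl carbinol (epimer mixture)
Product: 11 C6 vinyl ketone (1-oxoprop-2-enyl group on C5)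
Conditions: DMP, NaHCO3, CH2Cl2, 0 °C
Reagents that add atoms: none
Why: Buffered Dess–Martin oxidation of the allylic alcohol should give the enone without hydrolysing the silyl enol ether or epimerising C5, which is shielded by two quaternary neighbours.

Step 8
Reactants: 11 C6 vinyl ketone
Product: 13 (6S)-vinyl γ-lactone (C6–O–C9(=O) ring trans-fused to ring A), via hydroxy ester 12 (not isolated)
Conditions: (R)-1-methyl-3,3-diphenyltetrahydro-1H,3H-pyrrolo[1,2-c][1,3,2]oxazaborole (0.2 equiv), catecholborane, toluene, −78 °C; crude product, NaH (0.2 equiv), THF, 0 °C to rt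
Reagents that add atoms: none
Why: Corey–Bakshi–Shibata reduction delivers hydride under catalyst control, with the fully substituted ring carbon C5 as the large and the vinyl group as the small substituent, so the (R)-catalyst should give the (6S)-carbinol (the future equatorial 6α-OH), and the alkoxide then closes the γ-lactone on the C9 ester, which prepares C9 for a clean mono-addition.

Step 9
Reactants: 13 (6S)-vinyl γ-lactone
Product: 15 (6S)-hydroxy dienone (C9 isopropenyl ketone on C10 and C6 vinyl carbinol on C5), via lithium lactolate 14 (not isolated)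
Conditions: CH2=C(CH3)Li (from 2-bromopropene and t-BuLi, Et2O, −78 °C), THF, −78 °C
Reagents that add atoms: isopropenyllithium, [Li]C(C)=C
Why: Alkenyllithium addition to a lactone stops at the tetrahedral lithium lactolate at low temperature, so work-up should release the α-methyl enone and the C6 carbinol without over-addition, and quaternary C10 excludes enolisation.

Step 10
Reactants: 15 (6S)-hydroxy dienone
Product: 16 C6 TBS ether of 15
Conditions: TBSOTf, 2,6-lutidine, CH2Cl2, −78 to 0 °C
Reagents that add atoms: tert-butyldimethylsilyl triflate, CC(C)(C)[Si](C)(C)OS(=O)(=O)C(F)(F)F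
Why: Silylation of the secondary alcohol (γ-hydroxy ketones favour the open form and this enone has no enolisable position) fixes the open-chain dienone and protects C6 for the later enolate chemistry.

Step 11
Reactants: 16 silyl-protected dienone
Product: 17 bicyclic enone (ring B closed: C7=C8 with C8 methyl, C9 ketone, 6α-OTBS; ring A unchanged)
Conditions: second-generation Grubbs catalyst RuCl2(=CHPh)(H2IMes)(PCy3) (10 mol%), toluene, 80 °C, argon sparge
Reagents that add atoms: none
Why: Ring-closing metathesis should initiate at the monosubstituted C7 vinyl group and close on the 1,1-disubstituted enone alkene to give the 2-methylcyclohexenone trans-fused to ring A, while the trisubstituted silyl enol ether cannot form a ring with either partner.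

Step 12
Reactants: 17 bicyclic enone
Product: 19 C9 enol triflate (C8=C9, C7 now CH2), via lithium enolate 18 (not isolated)
Conditions: LiBH(s-Bu)3, THF, −78 °C; then N-(5-chloropyridin-2-yl)-bis(trifluoromethanesulfonyl)imide, −78 to 0 °C
Reagents that add atoms: N-(5-chloropyridin-2-yl)-bis(trifluoromethanesulfonyl)imide (Comins reagent), FC(F)(F)S(=O)(=O)N(c1ccc(Cl)cn1)S(=O)(=O)C(F)(F)F
Why: Conjugate hydride addition to the α-methyl enone, whose β-carbon C7 bears hydrogen and whose carbonyl is shielded by quaternary C10, gives the C8=C9 enolate regiospecifically, and O-triflation traps it as the tetrasubstituted enol triflate.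

Step 13
Reactants: 19 C9 enol triflate
Product: 20 9-vinyl diene (C8=C9–C11=C12)
Conditions: CH2=CHSnBu3, Pd(PPh3)4 (10 mol%), LiCl, THF, 65 °C
Reagents that add atoms: tributyl(vinyl)stannane, C=C[Sn](CCCC)(CCCC)CCCC
Why: Stille coupling of hindered cyclohexenyl triflates with vinylstannanes in the presence of LiCl is dependable and installs C11 and C12 on C9.

Step 14
Reactants: 20 9-vinyl diene
Product: 21 C2 ketone (6α,19-bis-TBS ether retained)
Conditions: TBAF/AcOH (1:1, 1.2 equiv), THF, 0 °C
Reagents that add atoms: none
Why: Buffered fluoride cleaves the silyl enol ether selectively, because an enolate leaves silicon far more readily than an alkoxide, and the secondary and neopentyl TBS ethers should survive.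

Step 15
Reactants: 21 C2 ketone
Product: 22 2α-alcohol (equatorial OH)
Conditions: SmI2 (2.5 equiv), Et3N, H2O, THF, 0 °C, 5 min
Reagents that add atoms: none
Why: Electron-transfer reduction by SmI2 with water and amine passes through a ketyl that is protonated to the more stable equatorial alkoxide, as in dissolving-metal reductions, so the 2α-alcohol should form where hydride reagents, forced to the α-face by the syn-axial C19 and C20 groups, would give the axial 2β-epimer, and the twisted unactivated diene should be reduced far more slowly than the ketone.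

Step 16
Reactants: 22 2α-alcohol; 23 4-bromofuran-2(5H)-one
Product: 25 6,19-bis-TBS ether of the target, via B-alkyl-9-BBN borane 24 (not isolated)
Conditions: 9-BBN (3 equiv), THF, 0 °C to rt; then 23, PdCl2(dppf) (10 mol%), K3PO4, DMF/THF, H2O (5 equiv), 50 °C
Reagents that add atoms: none
Why: 9-BBN should hydroborate only the terminus of the monosubstituted C11=C12 alkene (the tetrasubstituted alkene is inert and the free C2–OH merely forms a borinate), and B-alkyl Suzuki–Miyaura coupling with the β-bromo butenolide, a vinylogous acyl bromide, forms C12–C13.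

Step 17
Reactants: 25 6,19-bis-TBS ether of the target
Product: 26 target, 2α,6α,19-trihydroxylabda-8,13-dien-16,15-olide
Conditions: HF·pyridine, pyridine/THF, 0 °C to rt
Reagents that add atoms: none
Why: Buffered fluoride cleavage of both silyl ethers should leave the butenolide and the tetrasubstituted alkene untouched and release the triol.

Compound list
1 | 1-(tert-butyldimethylsilyloxy)propan-2-one | CC(=O)CO[Si](C)(C)C(C)(C)C | starting material
2 | 1-(triphenylphosphoranylidene)propan-2-one | CC(=O)C=P(c1ccccc1)(c1ccccc1)c1ccccc1 | starting material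
3 | (E)-5-(tert-butyldimethylsilyloxy)-4-methylpent-3-en-2-one | CC(=O)/C=C(\C)CO[Si](C)(C)C(C)(C)C | intermediate
4 | (E)-2,5-bis(tert-butyldimethylsilyloxy)-4-methylpenta-1,3-diene (fragment 1) | C=C(O[Si](C)(C)C(C)(C)C)/C=C(\C)CO[Si](C)(C)C(C)(C)C | intermediate
5 | 2,2-dimethoxyacetaldehyde | COC(OC)C=O | starting material
6 | methyl 2-(triphenylphosphoranylidene)propanoate | COC(=O)C(C)=P(c1ccccc1)(c1ccccc1)c1ccccc1 | starting material
7 | methyl (E)-4,4-dimethoxy-2-methylbut-2-enoate | COC(OC)/C=C(\C)C(=O)OC | intermediate
8 | methyl (E)-2-methyl-4-oxobut-2-enoate (fragment 2) | O=C/C=C(\C)C(=O)OC | intermediate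
9 | ring A adduct: C2=C3 silyl enol ether, C6 aldehyde (β on C5), C9 methyl ester (α on C10), C19 CH2OTBS β | COC(=O)[C@@]1(C)CC(O[Si](C)(C)C(C)(C)C)=C[C@](C)(CO[Si](C)(C)C(C)(C)C)[C@@H]1C=O | intermediate
10 | C6 vinyl carbinol of 9 (C6 epimer mixture) | COC(=O)[C@@]1(C)CC(O[Si](C)(C)C(C)(C)C)=C[C@](C)(CO[Si](C)(C)C(C)(C)C)[C@@H]1C(O)C=C | intermediate
11 | C6 vinyl ketone | COC(=O)[C@@]1(C)CC(O[Si](C)(C)C(C)(C)C)=C[C@](C)(CO[Si](C)(C)C(C)(C)C)[C@@H]1C(=O)C=C | intermediate
12 | (6S)-hydroxy ester | COC(=O)[C@@]1(C)CC(O[Si](C)(C)C(C)(C)C)=C[C@](C)(CO[Si](C)(C)C(C)(C)C)[C@@H]1[C@@H](O)C=C | intermediate (not isolated)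
13 | (6S)-vinyl γ-lactone, C6–O–C9(=O), trans-fused to ring A | O=C1O[C@@H](C=C)[C@@H]2[C@]1(C)CC(O[Si](C)(C)C(C)(C)C)=C[C@]2(C)CO[Si](C)(C)C(C)(C)C | intermediate
14 | lithium lactolate from 13 and isopropenyllithium (C9 configuration undefined) | [Li]OC1(C(C)=C)O[C@@H](C=C)[C@@H]2[C@]1(C)CC(O[Si](C)(C)C(C)(C)C)=C[C@]2(C)CO[Si](C)(C)C(C)(C)C | intermediate (not isolated)
15 | (6S)-hydroxy dienone: C9 isopropenyl ketone, C6 vinyl carbinol | C=C(C)C(=O)[C@@]1(C)CC(O[Si](C)(C)C(C)(C)C)=C[C@](C)(CO[Si](C)(C)C(C)(C)C)[C@@H]1[C@@H](O)C=C | intermediate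
16 | C6 TBS ether of 15 | C=C(C)C(=O)[C@@]1(C)CC(O[Si](C)(C)C(C)(C)C)=C[C@](C)(CO[Si](C)(C)C(C)(C)C)[C@@H]1[C@@H](O[Si](C)(C)C(C)(C)C)C=C | intermediate
17 | bicyclic enone: C7=C8, C9 ketone, 6α-OTBS, C2=C3 silyl enol ether, 19-OTBS | CC1=C[C@H](O[Si](C)(C)C(C)(C)C)[C@H]2[C@@](C)(CO[Si](C)(C)C(C)(C)C)C=C(O[Si](C)(C)C(C)(C)C)C[C@]2(C)C1=O | intermediate
18 | lithium C8=C9 enolate | CC1=C(O[Li])[C@@]2(C)CC(O[Si](C)(C)C(C)(C)C)=C[C@](C)(CO[Si](C)(C)C(C)(C)C)[C@@H]2[C@@H](O[Si](C)(C)C(C)(C)C)C1 | intermediate (not isolated)
19 | C9 enol triflate (C8=C9) | CC1=C(OS(=O)(=O)C(F)(F)F)[C@@]2(C)CC(O[Si](C)(C)C(C)(C)C)=C[C@](C)(CO[Si](C)(C)C(C)(C)C)[C@@H]2[C@@H](O[Si](C)(C)C(C)(C)C)C1 | intermediate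
20 | 9-vinyl diene | CC1=C(C=C)[C@@]2(C)CC(O[Si](C)(C)C(C)(C)C)=C[C@](C)(CO[Si](C)(C)C(C)(C)C)[C@@H]2[C@@H](O[Si](C)(C)C(C)(C)C)C1 | intermediate
21 | C2 ketone | CC1=C(C=C)[C@@]2(C)CC(=O)C[C@](C)(CO[Si](C)(C)C(C)(C)C)[C@@H]2[C@@H](O[Si](C)(C)C(C)(C)C)C1 | intermediate
22 | 2α-alcohol | CC1=C(C=C)[C@@]2(C)C[C@@H](O)C[C@](C)(CO[Si](C)(C)C(C)(C)C)[C@@H]2[C@@H](O[Si](C)(C)C(C)(C)C)C1 | intermediate
23 | 4-bromofuran-2(5H)-one | O=C1OCC(Br)=C1 | starting material
24 | B-alkyl-9-BBN borane at C12 (C2–OH as its 9-BBN borinate) | CC1=C(CCB3C4CCCC3CCC4)[C@@]2(C)C[C@@H](OB3C4CCCC3CCC4)C[C@](C)(CO[Si](C)(C)C(C)(C)C)[C@@H]2[C@@H](O[Si](C)(C)C(C)(C)C)C1 | intermediate (not isolated)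
25 | 6,19-bis-TBS ether of the target | CC1=C(CCC2=CC(=O)OC2)[C@@]2(C)C[C@@H](O)C[C@](C)(CO[Si](C)(C)C(C)(C)C)[C@@H]2[C@@H](O[Si](C)(C)C(C)(C)C)C1 | intermediate
26 | 2α,6α,19-trihydroxylabda-8,13-dien-16,15-olide | CC1=C(CCC2=CC(=O)OC2)[C@@]2(C)C[C@@H](O)C[C@](C)(CO)[C@@H]2[C@@H](O)C1 | target

Total step count: 17. Longest linear sequence: 15 steps (1 → 3 → 4 → 9 → … → 26; the branch 5 → 7 → 8 → 9 → … → 26 is equally long).

Steps most likely to fail

Step 5. Bond formation between two fully substituted carbons may be too slow, because the inward C4 methyl disfavours the s-cis diene, so that protodesilylation of the diene or arrest at an open-chain Mukaiyama–Michael adduct takes over; the catalyst may also discriminate the faces of this β,β-disubstituted enal poorly. The fallback gives up enantioselective catalysis and resolves later. Setting out from 4 and 8, the cycloaddition is run with an achiral acid of the kind known for hindered 2-silyloxydienes (Tf2NH, or AlBr3/AlMe3, CH2Cl2, −78 °C), which gives 9 together with its antipode, the ent-adduct F1. Steps 6 and 7 are run on the racemate and give 10 and 11 together with the ent-carbinols F2 and the ent-vinyl ketone F3. The (R)-configured reduction catalyst of step 8 then turns both ketone enantiomers into 6S carbinols, namely 12 and the diastereomeric hydroxy ester F4. After lactonisation the diastereomeric lactone F5 is removed by chromatography, and the route is rejoined at 13.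

Step 15. Protonation of the ketyl may not be selective enough, leaving axial 2β-alcohol, or electron transfer may go on to reduce the conjugated diene. The fallback replaces thermodynamic reduction by kinetic reduction and inversion. Setting out from 21, NaBH4 (MeOH, 0 °C) delivers hydride from the open α-face to give the axial 2β-alcohol F6. Mitsunobu inversion (4-nitrobenzoic acid, PPh3, DIAD, toluene, 0 °C to rt) gives the 2α-(4-nitrobenzoate) F7, and methanolysis (K2CO3, MeOH, rt) rejoins the route at 22.

Step 11. The ruthenium alkylidene formed at the C7 vinyl group may fail to engage the hindered, electron-poor 1,1-disubstituted enone alkene, leading to stalling or intermolecular dimerisation. The fallback removes the electron-poor alkene by a redox detour. Setting out from 16, 1,2-reduction (i-Bu2AlH, CH2Cl2, −78 °C) gives the C9 allylic alcohol F8 as a C9 epimer mixture. Ring closure between two allylic-alcohol-type alkenes (second-generation Grubbs catalyst RuCl2(=CHPh)(H2IMes)(PCy3), CH2Cl2, 40 °C) gives the bicyclic allylic alcohol F9, and oxidation (DMP, NaHCO3, CH2Cl2) rejoins the route at 17.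

Further compounds
F1 | step 5 | ent-adduct (antipode of 9) | COC(=O)[C@]1(C)CC(O[Si](C)(C)C(C)(C)C)=C[C@@](C)(CO[Si](C)(C)C(C)(C)C)[C@H]1C=O
F2 | step 5 | ent-carbinols (antipodes of 10, C6 epimer mixture) | COC(=O)[C@]1(C)CC(O[Si](C)(C)C(C)(C)C)=C[C@@](C)(CO[Si](C)(C)C(C)(C)C)[C@H]1C(O)C=C
F3 | step 5 | ent-vinyl ketone (antipode of 11) | COC(=O)[C@]1(C)CC(O[Si](C)(C)C(C)(C)C)=C[C@@](C)(CO[Si](C)(C)C(C)(C)C)[C@H]1C(=O)C=C
F4 | step 5 | diastereomeric hydroxy ester (6S carbinol on the antipodal ring) | COC(=O)[C@]1(C)CC(O[Si](C)(C)C(C)(C)C)=C[C@@](C)(CO[Si](C)(C)C(C)(C)C)[C@H]1[C@@H](O)C=C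
F5 | step 5 | diastereomeric lactone (from F4) | O=C1O[C@@H](C=C)[C@H]2[C@@]1(C)CC(O[Si](C)(C)C(C)(C)C)=C[C@@]2(C)CO[Si](C)(C)C(C)(C)C
F6 | step 15 | axial 2β-alcohol (C2 epimer of 22) | CC1=C(C=C)[C@@]2(C)C[C@H](O)C[C@](C)(CO[Si](C)(C)C(C)(C)C)[C@@H]2[C@@H](O[Si](C)(C)C(C)(C)C)C1
F7 | step 15 | 2α-(4-nitrobenzoate) of 22 | CC1=C(C=C)[C@@]2(C)C[C@@H](OC(=O)c3ccc(cc3)[N+](=O)[O-])C[C@](C)(CO[Si](C)(C)C(C)(C)C)[C@@H]2[C@@H](O[Si](C)(C)C(C)(C)C)C1
F8 | step 11 | C9 allylic alcohol from 16 (C9 epimer mixture) | C=C(C)C(O)[C@@]1(C)CC(O[Si](C)(C)C(C)(C)C)=C[C@](C)(CO[Si](C)(C)C(C)(C)C)[C@@H]1[C@@H](O[Si](C)(C)C(C)(C)C)C=C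
F9 | step 11 | bicyclic allylic alcohol (C7=C8, C9 carbinol, C9 epimer mixture) | CC1=C[C@H](O[Si](C)(C)C(C)(C)C)[C@H]2[C@@](C)(CO[Si](C)(C)C(C)(C)C)C=C(O[Si](C)(C)C(C)(C)C)C[C@]2(C)C1O
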